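**Retrosynthetic overview**

1. Numbering: lactone O1–C2(=O)–C3–C4–C5; C7 is the benzylic carbon between C3 and ring A (3,4-dimethoxyphenyl); C7' is the benzylic carbon between C4 and ring B (catechol). The strategy rests on C3 being bonded to C4 and 1,3-related to C7' while carrying C2(=O) and, at the ketone level, C7(=O). A C3 carbene can therefore close the C3/C4/C7' triad as a cyclopropane, and the extra C3–C7' bond (two acceptors on one end, donor aryl on the other) can be removed by hydrogenolysis.
2. 12 ⇐ 10 (C7 ketone to CH2) ⇐ 8 (hydrogenolysis of C3–C7' and of both O-benzyl ethers, then C3 equilibration to trans).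
3. 8 ⇐ 7: intramolecular carbenoid cyclopropanation that forms C3–C4 and the sacrificial C3–C7' bond and closes the lactone and the cyclopropane in one step.
4. 7 ⇐ 6 (diazo transfer) ⇐ 4 + 5 (ester exchange); 4 ⇐ 1 + 2 (olefination, ester reduction).
5. Ring order: rings A and B are bought; the lactone and the cyclopropane form together in step 5; the cyclopropane is opened in step 6 and the lactone remains.

Key step: step 5

Assumption: the sense of induction of a chiral dirhodium carboxylate with this tethered acceptor/acceptor carbenoid cannot be predicted with confidence; the route takes whichever antipode of Rh2(TCPTTL)4 (from L- or D-tert-leucine) delivers the drawn enantiomer of 8 in a test run.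

**Route**

Step 1
Reactants: 1 3,4-bis(benzyloxy)benzaldehyde; 2 triethyl phosphonoacetate
Product: 3 ethyl (E)-3-[3,4-bis(benzyloxy)phenyl]prop-2-enoate
Conditions: NaH, THF, 0 °C → rt
Reagents that add atoms: none
Why: Horner–Wadsworth–Emmons olefination of an aromatic aldehyde with a stabilised phosphonate anion should give the E-cinnamate selectively, and the benzyl ethers are inert to NaH.

Step 2
Reactants: 3 ethyl (E)-3-[3,4-bis(benzyloxy)phenyl]prop-2-enoate
Product: 4 (E)-3-[3,4-bis(benzyloxy)phenyl]prop-2-en-1-ol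
Conditions: i-Bu2AlH (2.5 equiv), CH2Cl2, −78 → 0 °C; aq. potassium sodium tartrate
Reagents that add atoms: none
Why: 1,2-reduction of a conjugated ester by i-Bu2AlH at low temperature should deliver the allylic alcohol without touching the alkene or the benzyl ethers.

Step 3
Reactants: 4 (E)-3-[3,4-bis(benzyloxy)phenyl]prop-2-en-1-ol; 5 ethyl 3-(3,4-dimethoxyphenyl)-3-oxopropanoate
Product: 6 (E)-3-[3,4-bis(benzyloxy)phenyl]prop-2-en-1-yl 3-(3,4-dimethoxyphenyl)-3-oxopropanoate
Conditions: DMAP (0.3 equiv), toluene, reflux, 4 Å MS (Soxhlet, removal of EtOH)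
Reagents that add atoms: none
Why: DMAP-catalysed transesterification of a β-ketoester runs under neutral conditions through the acylketene/enol manifold and is driven by removal of ethanol, so the acid-sensitive electron-rich cinnamyl alcohol is not ionised.

Step 4
Reactants: 6 (E)-3-[3,4-bis(benzyloxy)phenyl]prop-2-en-1-yl 3-(3,4-dimethoxyphenyl)-3-oxopropanoate
Product: 7 (E)-3-[3,4-bis(benzyloxy)phenyl]prop-2-en-1-yl 2-diazo-3-(3,4-dimethoxyphenyl)-3-oxopropanoate
Conditions: p-ABSA, Et3N, MeCN, 0 °C → rt
Reagents that add atoms: 4-acetamidobenzenesulfonyl azide (p-ABSA), CC(=O)Nc1ccc(cc1)S(=O)(=O)N=[N+]=[N-]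
Why: Regitz diazo transfer to the doubly activated methylene of a β-ketoester proceeds with a sulfonyl azide and a tertiary amine, and the alkene and benzyl ethers are spectators.

Step 5
Reactants: 7 (E)-3-[3,4-bis(benzyloxy)phenyl]prop-2-en-1-yl 2-diazo-3-(3,4-dimethoxyphenyl)-3-oxopropanoate
Product: 8 (1S,5R,6S)-6-[3,4-bis(benzyloxy)phenyl]-1-(3,4-dimethoxybenzoyl)-3-oxabicyclo[3.1.0]hexan-2-one
Conditions: Rh2(TCPTTL)4 (1 mol %, the enantiomer that gives 8), CH2Cl2, 0 °C → rt, slow addition of 7
Reagents that add atoms: none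
Why: Rh2(TCPTTL)4 expels N2 from 7 to give an electrophilic rhodium carbenoid at C3, flanked by the aryl ketone and the ester, which adds to the tethered electron-rich E-styrene in a concerted but asynchronous (2+1) cycloaddition (intramolecular carbenoid cyclopropanation). The closest known reaction type is the catalytic asymmetric intramolecular cyclopropanation of allyl α-diazo-β-ketoesters and, for the catalyst, the cyclopropanation of styrenes with α-aroyl diazoacetates by phthalimido-tert-leucinate dirhodium carboxylates, where an electron-rich aryl ketone acts as the stereocontrolling substituent. The lactone closes 5-exo-trig by attack of C3 on the proximal alkene carbon C4, and the cyclopropane closes 3-exo onto the benzylic carbon C7', where the developing positive charge is stabilised by the dialkoxyaryl ring. C4 (C5 of the bicycle) is set by the alkene face selected in the chiral pocket of the catalyst, C3 (C1) follows from the obligatory cis fusion of the five- and three-membered rings, and C7' (C6) from stereospecific transfer of the E geometry, which places the aryl group exo. The step needs enantioface selectivity at C4 only, plus chemoselectivity for alkene addition over 1,4 C–H insertion at the allylic OCH2 and over O-closure of a zwitterion to a dihydrofuran; the five-atom tether and the nucleophilic styrene favour alkene addition, and a dihydrofuran by-product would in any case converge on 10 in step 6 with C4 unchanged.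

Step 6
Reactants: 8 (1S,5R,6S)-6-[3,4-bis(benzyloxy)phenyl]-1-(3,4-dimethoxybenzoyl)-3-oxabicyclo[3.1.0]hexan-2-one
Product: 10 (3S,4R)-4-(3,4-dihydroxybenzyl)-3-(3,4-dimethoxybenzoyl)dihydrofuran-2(3H)-one, via C3-epimeric keto lactone 9 (not isolated)
Conditions: H2 (1 atm), 10% Pd/C, EtOAc, rt; filter; then Et3N (0.1 equiv), degassed EtOAc, rt, Ar
Reagents that add atoms: none
Why: Catalytic hydrogenolysis should cleave the push–pull C3–C7' bond of the donor–acceptor cyclopropane (benzylic at C7' and doubly α-carbonyl at C3, hence the weakest ring bond) together with both O-benzyl ethers, after which the C3–H between two carbonyls equilibrates through the enol to the more stable trans lactone while C4 is untouched.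

Step 7
Reactants: 10 (3S,4R)-4-(3,4-dihydroxybenzyl)-3-(3,4-dimethoxybenzoyl)dihydrofuran-2(3H)-one
Product: 12 (3R,4R)-4-(3,4-dihydroxybenzyl)-3-(3,4-dimethoxybenzyl)dihydrofuran-2(3H)-one (target), via benzylic carbinol 11 (not isolated)
Conditions: H2 (4 atm), 10% Pd/C, AcOH, HClO4 (cat.), rt, Ar-degassed
Reagents that add atoms: none
Why: Acid-promoted hydrogenolysis of an electron-rich aryl ketone over Pd/C runs through carbinol 11 to the C7 methylene, and once the ketone is reduced C3 is no longer readily enolised, so the trans relationship to C4 fixed in 10 should be carried into the target.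

**Compound list**

1 | 3,4-bis(benzyloxy)benzaldehyde | O=Cc1ccc(OCc2ccccc2)c(OCc2ccccc2)c1 | starting material
2 | triethyl phosphonoacetate | CCOC(=O)CP(=O)(OCC)OCC | starting material
3 | ethyl (E)-3-[3,4-bis(benzyloxy)phenyl]prop-2-enoate | CCOC(=O)/C=C/c1ccc(OCc2ccccc2)c(OCc2ccccc2)c1 | intermediate
4 | (E)-3-[3,4-bis(benzyloxy)phenyl]prop-2-en-1-ol | OC/C=C/c1ccc(OCc2ccccc2)c(OCc2ccccc2)c1 | intermediate
5 | ethyl 3-(3,4-dimethoxyphenyl)-3-oxopropanoate | CCOC(=O)CC(=O)c1ccc(OC)c(OC)c1 | starting material
6 | (E)-3-[3,4-bis(benzyloxy)phenyl]prop-2-en-1-yl 3-(3,4-dimethoxyphenyl)-3-oxopropanoate | COc1ccc(C(=O)CC(=O)OC/C=C/c2ccc(OCc3ccccc3)c(OCc3ccccc3)c2)cc1OC | intermediate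
7 | (E)-3-[3,4-bis(benzyloxy)phenyl]prop-2-en-1-yl 2-diazo-3-(3,4-dimethoxyphenyl)-3-oxopropanoate | COc1ccc(C(=O)C(=[N+]=[N-])C(=O)OC/C=C/c2ccc(OCc3ccccc3)c(OCc3ccccc3)c2)cc1OC | intermediate
8 | (1S,5R,6S)-6-[3,4-bis(benzyloxy)phenyl]-1-(3,4-dimethoxybenzoyl)-3-oxabicyclo[3.1.0]hexan-2-one | O=C1OC[C@@H]2[C@@H](c3ccc(OCc4ccccc4)c(OCc4ccccc4)c3)[C@]12C(=O)c1ccc(OC)c(OC)c1 | intermediate
9 | (4R)-4-(3,4-dihydroxybenzyl)-3-(3,4-dimethoxybenzoyl)dihydrofuran-2(3H)-one, mixture of C3 epimers | COc1ccc(C(=O)C2C(=O)OC[C@@H]2Cc2ccc(O)c(O)c2)cc1OC | intermediate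
10 | (3S,4R)-4-(3,4-dihydroxybenzyl)-3-(3,4-dimethoxybenzoyl)dihydrofuran-2(3H)-one (trans) | COc1ccc(C(=O)[C@H]2C(=O)OC[C@@H]2Cc2ccc(O)c(O)c2)cc1OC | intermediate
11 | (3S,4R)-4-(3,4-dihydroxybenzyl)-3-[(3,4-dimethoxyphenyl)(hydroxy)methyl]dihydrofuran-2(3H)-one, both carbinol epimers | COc1ccc(C(O)[C@H]2C(=O)OC[C@@H]2Cc2ccc(O)c(O)c2)cc1OC | intermediate
12 | (3R,4R)-4-(3,4-dihydroxybenzyl)-3-(3,4-dimethoxybenzyl)dihydrofuran-2(3H)-one | COc1ccc(C[C@H]2C(=O)OC[C@@H]2Cc2ccc(O)c(O)c2)cc1OC | target

**Step count**

Total: 7 steps. Longest linear sequence: 7 steps (1 → 3 → 4 → 6 → 7 → 8 → 10 → 12).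

**Steps most likely to fail**

1. Step 5. The main risk is insufficient discrimination of the alkene faces by the catalyst, since tethered carbenoids bearing two acceptors are demanding in the intramolecular mode. A second risk is diversion of the carbenoid into C–H insertion at the allylic OCH2.
Fallback (sets out from 4, returns at 12): the stereocentre C4 is made by carbenoid C–H insertion instead of cyclopropanation, and C3 by enolate alkylation. Diimide reduction of 4 (2-nitrobenzenesulfonyl hydrazide, Et3N, CH2Cl2, rt) saturates the alkene without touching the benzyl ethers and gives 3-[3,4-bis(benzyloxy)phenyl]propan-1-ol F1. Acylation with bromoacetyl bromide (NaHCO3, MeCN, 0 °C) gives 3-[3,4-bis(benzyloxy)phenyl]propyl 2-bromoacetate F2. Treatment with N,N'-ditosylhydrazine and DBU (THF, 0 °C) gives 3-[3,4-bis(benzyloxy)phenyl]propyl 2-diazoacetate F3. Intramolecular C–H insertion at the homobenzylic CH2 with a chiral dirhodium carboxamidate, Rh2(4S-MPPIM)4 or its 4R antipode, whichever delivers the 4R series (CH2Cl2, reflux), gives (4R)-4-[3,4-bis(benzyloxy)benzyl]dihydrofuran-2(3H)-one F4. Enolate alkylation anti to the C4 substituent (LiN(SiMe3)2, THF, −78 °C; 3,4-dimethoxybenzyl bromide) gives (3R,4R)-4-[3,4-bis(benzyloxy)benzyl]-3-(3,4-dimethoxybenzyl)dihydrofuran-2(3H)-one F5. Hydrogenolysis of the benzyl ethers (H2, Pd/C, EtOAc) gives 12.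

2. Step 7. The reduction may stall at the carbinol stage. In the strong acid the C7 carbinol may also ionise, followed either by Friedel–Crafts ring closure onto ring B or by dehydration and re-hydrogenation, which would scramble C3.
Fallback (sets out from 10, returns at 12): the C7 oxygen is removed as a benzylic ester under neutral conditions, so no cation is formed. NaBH4 (MeOH–THF, −20 °C) reduces the ketone of 10 to carbinol 11, which is isolated this time. Ac2O in pyridine (0 °C → rt) gives (3S,4R)-4-(3,4-diacetoxybenzyl)-3-[acetoxy(3,4-dimethoxyphenyl)methyl]dihydrofuran-2(3H)-one F6. Neutral hydrogenolysis of the benzylic acetate (H2, 1 atm, Pd/C, EtOAc) gives (3R,4R)-4-(3,4-diacetoxybenzyl)-3-(3,4-dimethoxybenzyl)dihydrofuran-2(3H)-one F7. NH4OAc in aqueous MeOH (rt, Ar) removes the two aryl acetates and gives 12.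

3. Step 6. The wrong benzylic cyclopropane bond (C4–C7' instead of C3–C7') may be cleaved, the ring opening may be incomplete once the benzyl ethers have gone, or the ketone may be reduced unevenly before C3 has equilibrated.
Fallback (sets out from 8, returns at 10): the cyclopropane is opened by single-electron transfer instead of on a metal surface. SmI2 (2.5 equiv, THF–MeOH, −78 °C) forms the ketyl of the aryl ketone, the cyclopropylcarbinyl radical fragments along the bond that releases the benzylic radical (C3–C7'), and a second electron transfer and protonation give (3S,4R)-4-[3,4-bis(benzyloxy)benzyl]-3-(3,4-dimethoxybenzoyl)dihydrofuran-2(3H)-one F8 with the benzyl ethers intact. Hydrogenolysis of the benzyl ethers alone (H2, 1 atm, Pd/C, EtOAc) then gives 10.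

**Further compounds**

F1 | step 5 | 3-[3,4-bis(benzyloxy)phenyl]propan-1-ol | OCCCc1ccc(OCc2ccccc2)c(OCc2ccccc2)c1
F2 | step 5 | 3-[3,4-bis(benzyloxy)phenyl]propyl 2-bromoacetate | O=C(CBr)OCCCc1ccc(OCc2ccccc2)c(OCc2ccccc2)c1
F3 | step 5 | 3-[3,4-bis(benzyloxy)phenyl]propyl 2-diazoacetate | [N-]=[N+]=CC(=O)OCCCc1ccc(OCc2ccccc2)c(OCc2ccccc2)c1
F4 | step 5 | (4R)-4-[3,4-bis(benzyloxy)benzyl]dihydrofuran-2(3H)-one | O=C1C[C@@H](Cc2ccc(OCc3ccccc3)c(OCc3ccccc3)c2)CO1
F5 | step 5 | (3R,4R)-4-[3,4-bis(benzyloxy)benzyl]-3-(3,4-dimethoxybenzyl)dihydrofuran-2(3H)-one | COc1ccc(C[C@H]2C(=O)OC[C@@H]2Cc2ccc(OCc3ccccc3)c(OCc3ccccc3)c2)cc1OC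
F6 | step 7 | (3S,4R)-4-(3,4-diacetoxybenzyl)-3-[acetoxy(3,4-dimethoxyphenyl)methyl]dihydrofuran-2(3H)-one | COc1ccc(C(OC(C)=O)[C@H]2C(=O)OC[C@@H]2Cc2ccc(OC(C)=O)c(OC(C)=O)c2)cc1OC
F7 | step 7 | (3R,4R)-4-(3,4-diacetoxybenzyl)-3-(3,4-dimethoxybenzyl)dihydrofuran-2(3H)-one | COc1ccc(C[C@H]2C(=O)OC[C@@H]2Cc2ccc(OC(C)=O)c(OC(C)=O)c2)cc1OC
F8 | step 6 | (3S,4R)-4-[3,4-bis(benzyloxy)benzyl]-3-(3,4-dimethoxybenzoyl)dihydrofuran-2(3H)-one | COc1ccc(C(=O)[C@H]2C(=O)OC[C@@H]2Cc2ccc(OCc3ccccc3)c(OCc3ccccc3)c2)cc1OC
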